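The two rings are numbered as follows. Ring A is C1(OH), C2(Br), C4(Br), C6(O bridge). Ring B is C1'(O bridge), C2'(OH), C3'(Br), C5'(Br), C6'(Br). C3, C5 and C4' carry H.
Enabling feature: C2 and C4 of ring A and C3' and C5' of ring B each lie ortho or para to the OH of their own ring. C6' is meta to the ring B OH, so only that bromine has to be bought in.
Cuts, in retrosynthetic order: the four C–Br bonds at C2, C4, C3' and C5'; the O–CH3 bond of a ring A methyl ether; the C2'–O bond (phenol back to aldehyde); the C1'–O bridge bond.
Forward: both benzene rings are purchased and joined at the bridge oxygen by SNAr. The formyl carbon on C2' is then exchanged for oxygen by Baeyer–Villiger oxidation, BBr3 frees the ring A phenol, and one bromination ends the route. No ring is built.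
Stereochemistry: none to set, because the target has no stereocentre.

Key step: step 4

Remark: the diaryl ether axis is assumed to rotate freely at room temperature, so every compound is handled as a single achiral species. Compounds 1 and 2 are taken to be catalogue chemicals.

Step 1
Reactants: 1 2-methoxyphenol (guaiacol); 2 3-bromo-2-fluorobenzaldehyde
Product: 3 3-bromo-2-(2-methoxyphenoxy)benzaldehyde
Conditions: K2CO3 (1.5 equiv), DMF, 100 °C, N2
Reagents that add atoms: none
Why: Nucleophilic aromatic substitution (SNAr, addition–elimination): the formyl group ortho to fluorine stabilises the Meisenheimer adduct, fluoride leaves far faster than bromide, and the bromine sits meta to the aldehyde and is not activated, so potassium guaiacolate should attack only the C–F carbon.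

Step 2
Reactants: 3 3-bromo-2-(2-methoxyphenoxy)benzaldehyde
Product: 5 3-bromo-2-(2-methoxyphenoxy)phenol, via aryl formate 4 (not isolated)
Conditions: mCPBA (1.4 equiv), CH2Cl2, 0 °C to rt; aq. Na2SO3/NaHCO3 wash, concentrate; then K2CO3 (cat.), MeOH, rt
Reagents that add atoms: mCPBA (3-chloroperoxybenzoic acid), OOC(=O)c1cccc(Cl)c1
Why: Baeyer–Villiger oxidation of an ortho-aryloxybenzaldehyde (the peracid counterpart of the Dakin reaction): in the Criegee adduct the aryl group, enriched by the ether oxygen ortho to the migrating carbon, should shift to oxygen in preference to hydride, and the labile formate is then cleaved by base-catalysed transesterification in MeOH without touching the methyl ether, the bridge or the bromide.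

Step 3
Reactants: 5 3-bromo-2-(2-methoxyphenoxy)phenol
Product: 6 3-bromo-2-(2-hydroxyphenoxy)phenol
Conditions: BBr3 (3 equiv), CH2Cl2, −78 °C to rt; then ice/H2O
Reagents that add atoms: none
Why: Lewis-acid-mediated aryl methyl ether cleavage: BBr3 binds the methoxy oxygen and bromide removes the methyl group by SN2 attack, whereas the diaryl ether and the C–Br bond offer no sp3 carbon and stay intact.

Step 4
Reactants: 6 3-bromo-2-(2-hydroxyphenoxy)phenol
Product: 7 3,4,6-tribromo-2-(3,5-dibromo-2-hydroxyphenoxy)phenol (target)
Conditions: Br2 (4.1 equiv, added slowly as a solution in AcOH), AcOH, rt to 40 °C; aq. NaHSO3 quench; crystallisation or chromatography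
Reagents that add atoms: bromine, BrBr
Why: Four consecutive electrophilic aromatic substitutions run in one flask: Br2 adds to a ring carbon to give an arenium ion whose charge is carried by the hydroxyl oxygen of the same ring, and loss of HBr restores the arene. The closest known reaction type is the exhaustive ortho/para bromination of phenols and of hydroxylated diphenyl ethers with Br2 in AcOH. The step forms no ring and no stereocentre. It needs site selectivity for C2 and C4 on ring A and C3' and C5' on ring B over the carbons that only the bridge oxygen activates (C3, C5, C4'); this is secured because a free OH is a much stronger donor than an aryloxy oxygen that shares its lone pairs between two progressively electron-poorer rings, and because the C6' bromine, being ortho to C5' and para to C3', directs to the same two carbons as the ring B hydroxyl. It also has to stop at four: once these sites are filled every remaining C–H is meta to its hydroxyl on a ring with two or three bromines, C4' is in addition flanked by bromine on both sides, and the charge of Br2 is held to a slight excess. Keeping both phenols free in a non-basic medium avoids phenoxide oxidation, and the bisulfite quench destroys leftover oxidant before isolation.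

Compound list
1 | 2-methoxyphenol (guaiacol) | COc1ccccc1O | starting material
2 | 3-bromo-2-fluorobenzaldehyde | O=Cc1cccc(Br)c1F | starting material
3 | 3-bromo-2-(2-methoxyphenoxy)benzaldehyde | COc1ccccc1Oc1c(Br)cccc1C=O | intermediate
4 | 3-bromo-2-(2-methoxyphenoxy)phenyl formate | COc1ccccc1Oc1c(Br)cccc1OC=O | intermediate
5 | 3-bromo-2-(2-methoxyphenoxy)phenol | COc1ccccc1Oc1c(O)cccc1Br | intermediate
6 | 3-bromo-2-(2-hydroxyphenoxy)phenol | Oc1ccccc1Oc1c(O)cccc1Br | intermediate
7 | 3,4,6-tribromo-2-(3,5-dibromo-2-hydroxyphenoxy)phenol | Oc1c(Br)cc(Br)cc1Oc1c(O)c(Br)cc(Br)c1Br | target

Total step count: 4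
Longest linear sequence: 4 steps (1 or 2, then 3, 5, 6, 7)

Steps most likely to fail

**Step 4.** Positional control may erode, with attack para to the bridge oxygen once the best sites are filled. The bromine count may also become uneven between the more reactive ring A and the less reactive ring B, which would leave congeners that are hard to separate.
- The fallback halogenates before deprotection and uses the methyl ether as a gate.
- Setting out from 5, three equivalents of Br2 in AcOH should fill C3' and C5' under the ring B hydroxyl and C4 under the ring A methoxy group. An anisole-type ring stops after one bromine, so this should give 3,4,6-tribromo-2-(5-bromo-2-methoxyphenoxy)phenol F1.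
- BBr3 in CH2Cl2 then frees 3,4,6-tribromo-2-(5-bromo-2-hydroxyphenoxy)phenol F2. In F2, C2 is the only carbon ortho or para to a hydroxyl that still bears hydrogen.
- One equivalent of NBS with catalytic i-Pr2NH in CH2Cl2 (amine-mediated ortho-bromination of phenols) places the last bromine there.
- The sequence comes back to the route at 7.

**Step 2.** Hydride migration may compete with aryl migration in the Criegee adduct, because the migrating ring carries an electron-withdrawing bromine. Conversion may also be slow enough for the peracid to begin attacking the electron-rich ring A.
- The fallback avoids any change of oxidation level by bringing in both oxygens as methyl ethers.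
- Setting out from 1, ortho-selective bromination (NBS, catalytic i-Pr2NH, CH2Cl2) gives 2-bromo-6-methoxyphenol F3, which can also be bought.
- Chan–Lam coupling of F3 with 2-methoxyphenylboronic acid (Cu(OAc)2, pyridine, 4 Å molecular sieves, CH2Cl2, air, rt) leaves the aryl bromide untouched. It gives 1-bromo-3-methoxy-2-(2-methoxyphenoxy)benzene F4.
- Excess BBr3 cleaves both methyl ethers.
- The sequence comes back to the route at 6.

**Step 1.** Addition to a fluoride flanked on both sides may be sluggish. The formyl group may also degrade through base or air at the temperature the displacement needs.
- The fallback changes the activating group to a nitrile, which tolerates harsher conditions.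
- Setting out from 1, SNAr on 3-bromo-2-fluorobenzonitrile (K2CO3, DMSO, 110 °C) gives 3-bromo-2-(2-methoxyphenoxy)benzonitrile F5.
- DIBAL-H in toluene at −78 °C, followed by dilute HCl, reduces the nitrile to the aldehyde.
- The sequence comes back to the route at 3.

Further compounds
F1 | step 4 | 3,4,6-tribromo-2-(5-bromo-2-methoxyphenoxy)phenol | COc1ccc(Br)cc1Oc1c(O)c(Br)cc(Br)c1Br
F2 | step 4 | 3,4,6-tribromo-2-(5-bromo-2-hydroxyphenoxy)phenol | Oc1ccc(Br)cc1Oc1c(O)c(Br)cc(Br)c1Br
F3 | step 2 | 2-bromo-6-methoxyphenol | COc1cccc(Br)c1O
F4 | step 2 | 1-bromo-3-methoxy-2-(2-methoxyphenoxy)benzene | COc1ccccc1Oc1c(OC)cccc1Br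
F5 | step 1 | 3-bromo-2-(2-methoxyphenoxy)benzonitrile | COc1ccccc1Oc1c(Br)cccc1C#N
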